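Rings are lettered A–H from the 2,4,6-trihydroxyphenyl end, and position 1 of each ring is the carbon whose oxygen leads back to the preceding ring. The target has no stereocentre; the one racemic centre made on the way is lost on aromatisation.
Cuts: first the 21 O–alkyl bonds. Then the outer ethers at O–C1, O–E1 and O–G1 (Ullmann), giving an A–B phenol, one C–D/E–F iodide used twice, and a G–H iodide. Then the inner ethers at O–D1, O–F1 and O–H1 (Chan–Lam), leading to one common iodophenol and two arylboronic acids.
Enabling feature: ring B has oxygen on B1, B3, B4 and B5 and hydrogen on B2 and B6, and the crowded ring A oxygen (B1) sits meta to the one oxygen (B5) that must stay free for chain growth. This is the pattern left when an ynol ether is stitched into a 3,4-dialkoxycyclobutenone, so ring B is cut at B1–B2, B5–B6 and B4–B5.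
Forward: ring B is the only ring constructed, and it grows on the ring A oxygen. The chain is then extended from B5–OH two rings at a time (A–B, A–D, A–F, A–H) by Ullmann coupling and hydrogenolysis, and BBr3 frees all phenols.

Key step: step 4

Remark: B4 is carried as a methyl ether (from methoxyketene) and B3 as an ethyl ether (from ethoxyacetylene). Benzyl is kept for D4 and F4 only, so that each hydrogenolysis exposes a single phenol.

Step 1
Reactants: 1 2,4,6-trimethoxyphenol; 2 trichloroethylene
Product: 4 2-{[(E)-1,2-dichloroethenyl]oxy}-1,3,5-trimethoxybenzene, via dichloroacetylene 3 (not isolated)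
Conditions: K2CO3, DMF, 70 °C
Reagents that add atoms: none
Why: Base-induced loss of HCl from 2 gives dichloroacetylene, and anti addition of the phenoxide to this unhindered sp carbon (nucleophilic addition to a haloalkyne, the standard entry to aryl 1,2-dichlorovinyl ethers) should give the E ether in spite of the two ortho-methoxy groups.

Step 2
Reactants: 4 2-{[(E)-1,2-dichloroethenyl]oxy}-1,3,5-trimethoxybenzene
Product: 7 2-(ethynyloxy)-1,3,5-trimethoxybenzene (ring A ethynyl ether), via chloroethynyl ether 5 (not isolated), via lithium acetylide 6 (not isolated)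
Conditions: n-BuLi (2.2 equiv), Et2O, −78 → −40 °C; then H2O, −78 → 0 °C
Reagents that add atoms: none
Why: This is the dichlorovinyl ether route to ynol ethers, in which the first equivalent of n-BuLi removes HCl to give the chloroalkyne, the second exchanges chlorine for lithium, and protonation gives the terminal ynol ether, which is used without storage.

Step 3
Reactants: 8 methoxyacetyl chloride; 9 ethoxyacetylene
Product: 11 (±)-3-ethoxy-4-methoxycyclobut-2-en-1-one, via methoxyketene 10 (not isolated)
Conditions: Et3N (slow addition), 9 (2 equiv, solution in hexanes), Et2O, 0 °C → rt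
Reagents that add atoms: none
Why: Dehydrochlorination gives methoxyketene, which undergoes the known ketene–alkoxyacetylene [2+2] cycloaddition with the nucleophilic CH carbon of 9 bonding to the ketene carbonyl carbon, so ethoxy ends at C3 and methoxy at C4 (the C4 centre is racemic and is lost in step 4).

Step 4
Reactants: 7 2-(ethynyloxy)-1,3,5-trimethoxybenzene; 11 (±)-3-ethoxy-4-methoxycyclobut-2-en-1-one
Product: 16 3-ethoxy-2-methoxy-5-(2,4,6-trimethoxyphenoxy)phenol (A–B phenol), via vinylketene 12 (not isolated), via vinylcyclobutenone 13 (not isolated), via dienylketene 14 (not isolated), via cyclohexadienone 15 (not isolated)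
Conditions: 7 (1.2 equiv), toluene, sealed tube, argon, 80 → 110 °C
Reagents that add atoms: none
Why: In this Danheiser benzannulation, thermal 4π electrocyclic opening of 11 (the C4 methoxy donor turning outward) gives vinylketene 12, whose ketene C=C adds [2+2] to ynol ether 7 to give 4-vinylcyclobutenone 13, and a second, reversible 4π opening gives dienylketene 14. Ring B then closes by thermal 6π electrocyclisation of 14, the ketene carbon bonding to the methoxy-bearing terminus (B5–B4), and dienone 15 tautomerises to phenol 16. The closest known reaction type is the cyclobutenone/alkoxyacetylene benzannulation that gives resorcinol monoethers. The only selectivity needed is the orientation of the [2+2] step: the ynol ether is polarised so that its CH carbon attacks the ketene carbonyl carbon (B6–B5), which leaves the oxygen-bearing alkyne carbon to bond to the ketene α-carbon (B1–B2) and puts the aryloxy group meta to the new hydroxyl. An aryl ynol ether has no β-hydrogen, so the retro-ene loss of alkene that limits alkyl ynol ethers on heating cannot occur, and the two ortho-methoxy groups twist ring A out of conjugation so that the oxygen lone pair still feeds the triple bond. No stereocentre is formed, and the racemic centres of 11, 13 and 15 vanish on aromatisation.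

Step 5
Reactants: 17 2,3,4-trimethoxybenzaldehyde
Product: 19 2,3,4-trimethoxyphenol, via aryl formate 18 (not isolated)
Conditions: 30% aq H2O2, H2SO4 (cat.), MeOH, rt
Reagents that add atoms: hydrogen peroxide, OO
Why: In this acid-catalysed Dakin (Baeyer–Villiger type) oxidation the electron-rich aryl group migrates to oxygen and the aryl formate is methanolysed in the same flask.

Step 6
Reactants: 19 2,3,4-trimethoxyphenol
Product: 20 6-iodo-2,3,4-trimethoxyphenol
Conditions: I2 (1.0 equiv), NaHCO3, THF–H2O, 0 °C → rt
Reagents that add atoms: iodine, II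
Why: Electrophilic aromatic iodination runs through the phenoxide, for which C6 is the only free ortho or para position while C5 is meta to the phenoxide oxygen, and I2/NaHCO3 is a standard mild system for electron-rich phenols.

Step 7
Reactants: 21 4-bromo-2,6-dimethoxyphenol
Product: 22 2-(benzyloxy)-5-bromo-1,3-dimethoxybenzene
Conditions: BnBr, K2CO3, DMF, rt → 50 °C
Reagents that add atoms: benzyl bromide, BrCc1ccccc1
Why: Williamson ether synthesis on the only hydroxyl, with a primary benzylic halide that reaches the flanked phenoxide without difficulty.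

Step 8
Reactants: 22 2-(benzyloxy)-5-bromo-1,3-dimethoxybenzene
Product: 25 [4-(benzyloxy)-3,5-dimethoxyphenyl]boronic acid, via aryllithium 23 (not isolated), via lithium arylborate 24 (not isolated)
Conditions: n-BuLi, THF, −78 °C; B(Oi-Pr)3, −78 °C → rt; 1 M aq HCl
Reagents that add atoms: triisopropyl borate, CC(C)OB(OC(C)C)OC(C)C; water, O
Why: Br/Li exchange at −78 °C outruns benzylic deprotonation, and borylation of the aryllithium followed by acid hydrolysis is the standard arylboronic acid synthesis.

Step 9
Reactants: 20 6-iodo-2,3,4-trimethoxyphenol; 25 [4-(benzyloxy)-3,5-dimethoxyphenyl]boronic acid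
Product: 26 2-[4-(benzyloxy)-3,5-dimethoxyphenoxy]-1-iodo-3,4,5-trimethoxybenzene (C–D/E–F iodide)
Conditions: 25 (2 equiv), Cu(OAc)2, pyridine, 4 Å MS, CH2Cl2, dry air, rt
Reagents that add atoms: none
Why: In the Chan–Lam coupling, transmetalation of the ortho-unsubstituted, electron-rich boronic acid to divalent copper, oxidation to trivalent copper and C–O reductive elimination all proceed at room temperature, conditions under which 2,6-disubstituted ortho-iodophenols are known to couple with the C–I bond untouched.

Step 10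
Reactants: 20 6-iodo-2,3,4-trimethoxyphenol; 27 (3,4,5-trimethoxyphenyl)boronic acid
Product: 28 1-iodo-3,4,5-trimethoxy-2-(3,4,5-trimethoxyphenoxy)benzene (G–H iodide)
Conditions: 27 (2 equiv), Cu(OAc)2, pyridine, 4 Å MS, CH2Cl2, dry air, rt
Reagents that add atoms: none
Why: This is the same Chan–Lam coupling as in step 9, with a commercial boronic acid of the same electronic and steric type.

Step 11
Reactants: 16 A–B phenol; 26 C–D/E–F iodide
Product: 29 A–D tetramer benzyl ether (B5–O–C1 formed; D4 OBn)
Conditions: 26 (1.3 equiv), CuI (10 mol %), picolinic acid (20 mol %), K3PO4, DMSO, argon, 90 °C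
Reagents that add atoms: none
Why: The Ullmann diaryl ether synthesis with a picolinate complex of monovalent copper suits ortho-substituted partners, and since 16 has one hydroxyl with a single ortho substituent and 26 has one C–I bond, only one ether can form.

Step 12
Reactants: 29 A–D tetramer benzyl ether
Product: 30 A–D tetramer phenol (D4 OH)
Conditions: H2 (1 atm), 10% Pd/C, EtOAc–MeOH, rt
Reagents that add atoms: none
Why: Catalytic hydrogenolysis removes the only benzyl ether, while methyl, ethyl and diaryl ethers are inert and no halogen is left in the molecule.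

Step 13
Reactants: 30 A–D tetramer phenol; 26 C–D/E–F iodide
Product: 31 A–F hexamer benzyl ether (D4–O–E1 formed; F4 OBn)
Conditions: 26 (1.5 equiv), CuI (20 mol %), picolinic acid (40 mol %), K3PO4, DMSO, argon, 100 °C
Reagents that add atoms: none
Why: This is the same Ullmann coupling, now with a phenoxide flanked by two methoxy groups, a class of hindered phenol this catalyst system is known to arylate, with the easily made iodide in excess to offset hydrodeiodination.

Step 14
Reactants: 31 A–F hexamer benzyl ether
Product: 32 A–F hexamer phenol (F4 OH)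
Conditions: H2 (1 atm), 10% Pd/C, EtOAc–MeOH, rt
Reagents that add atoms: none
Why: Catalytic hydrogenolysis of the single benzyl ether, as in step 12.

Step 15
Reactants: 32 A–F hexamer phenol; 28 G–H iodide
Product: 33 fully alkylated octamer (F4–O–G1 formed; 20 OMe and 1 OEt)
Conditions: 28 (1.5 equiv), CuI (20 mol %), picolinic acid (40 mol %), K3PO4, DMSO, argon, 100 °C
Reagents that add atoms: none
Why: This Ullmann diaryl ether synthesis is of the same type as step 13 and completes the seven ether bridges.

Step 16
Reactants: 33 fully alkylated octamer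
Product: 34 CNP0175816.0 (target)
Conditions: BBr3 (excess), CH2Cl2, argon, −78 °C → rt; then degassed H2O, 0 °C; isolation under argon (Sephadex LH-20)
Reagents that add atoms: none
Why: In this Lewis acid dealkylation of aryl alkyl ethers, BBr3 binds each alkyl ether oxygen and bromide removes methyl or ethyl by SN2, diaryl ether C–O bonds offer no sp3 carbon for attack, and hydrolysis of the aryl borates frees the 21 phenols.

Compound list
1 | 2,4,6-trimethoxyphenol | COc1cc(OC)c(O)c(OC)c1 | starting material
2 | trichloroethylene | ClC=C(Cl)Cl | starting material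
3 | dichloroacetylene | ClC#CCl | intermediate
4 | 2-{[(E)-1,2-dichloroethenyl]oxy}-1,3,5-trimethoxybenzene | COc1cc(OC)c(O/C(Cl)=C\Cl)c(OC)c1 | intermediate
5 | 2-[(chloroethynyl)oxy]-1,3,5-trimethoxybenzene | ClC#COc1c(OC)cc(OC)cc1OC | intermediate
6 | lithium (2,4,6-trimethoxyphenoxy)acetylide | [Li]C#COc1c(OC)cc(OC)cc1OC | intermediate
7 | 2-(ethynyloxy)-1,3,5-trimethoxybenzene | C#COc1c(OC)cc(OC)cc1OC | intermediate
8 | methoxyacetyl chloride | COCC(=O)Cl | starting material
9 | ethoxyacetylene | C#COCC | starting material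
10 | methoxyketene | COC=C=O | intermediate
11 | (±)-3-ethoxy-4-methoxycyclobut-2-en-1-one (racemic) | CCOC1=CC(=O)C1OC | intermediate
12 | (3Z)-3-ethoxy-4-methoxybuta-1,3-dien-1-one | O=C=C/C(OCC)=C/OC | intermediate
13 | (±)-4-[(Z)-1-ethoxy-2-methoxyethenyl]-3-(2,4,6-trimethoxyphenoxy)cyclobut-2-en-1-one (racemic) | O=C1C=C(Oc2c(OC)cc(OC)cc2OC)C1/C(OCC)=C/OC | intermediate
14 | (3E,5Z)-5-ethoxy-6-methoxy-3-(2,4,6-trimethoxyphenoxy)hexa-1,3,5-trien-1-one | O=C=C/C(Oc1c(OC)cc(OC)cc1OC)=C\C(OCC)=C\OC | intermediate
15 | (±)-5-ethoxy-6-methoxy-3-(2,4,6-trimethoxyphenoxy)cyclohexa-2,4-dien-1-one (racemic) | CCOC1=CC(Oc2c(OC)cc(OC)cc2OC)=CC(=O)C1OC | intermediate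
16 | 3-ethoxy-2-methoxy-5-(2,4,6-trimethoxyphenoxy)phenol (A–B phenol: B1 O–ring A, B3 OEt, B4 OMe, B5 OH) | CCOc1cc(Oc2c(OC)cc(OC)cc2OC)cc(O)c1OC | intermediate
17 | 2,3,4-trimethoxybenzaldehyde | COc1ccc(C=O)c(OC)c1OC | starting material
18 | 2,3,4-trimethoxyphenyl formate | COc1ccc(OC=O)c(OC)c1OC | intermediate
19 | 2,3,4-trimethoxyphenol | COc1ccc(O)c(OC)c1OC | intermediate
20 | 6-iodo-2,3,4-trimethoxyphenol | COc1cc(I)c(O)c(OC)c1OC | intermediate
21 | 4-bromo-2,6-dimethoxyphenol | COc1cc(Br)cc(OC)c1O | starting material
22 | 2-(benzyloxy)-5-bromo-1,3-dimethoxybenzene | COc1cc(Br)cc(OC)c1OCc1ccccc1 | intermediate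
23 | [4-(benzyloxy)-3,5-dimethoxyphenyl]lithium | [Li]c1cc(OC)c(OCc2ccccc2)c(OC)c1 | intermediate
24 | lithium [4-(benzyloxy)-3,5-dimethoxyphenyl]triisopropoxyborate | [Li+].CC(C)O[B-](OC(C)C)(OC(C)C)c1cc(OC)c(OCc2ccccc2)c(OC)c1 | intermediate
25 | [4-(benzyloxy)-3,5-dimethoxyphenyl]boronic acid | OB(O)c1cc(OC)c(OCc2ccccc2)c(OC)c1 | intermediate
26 | 2-[4-(benzyloxy)-3,5-dimethoxyphenoxy]-1-iodo-3,4,5-trimethoxybenzene (C–D/E–F iodide) | COc1cc(I)c(Oc2cc(OC)c(OCc3ccccc3)c(OC)c2)c(OC)c1OC | intermediate
27 | (3,4,5-trimethoxyphenyl)boronic acid | COc1cc(B(O)O)cc(OC)c1OC | starting material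
28 | 1-iodo-3,4,5-trimethoxy-2-(3,4,5-trimethoxyphenoxy)benzene (G–H iodide) | COc1cc(I)c(Oc2cc(OC)c(OC)c(OC)c2)c(OC)c1OC | intermediate
29 | A–D tetramer benzyl ether: ring A 2,4,6-tri-OMe; ring B 3-OEt, 4-OMe, 5-O–C1; ring C 2-O–D1, 3,4,5-tri-OMe; ring D 3,5-di-OMe, 4-OBn | COc1cc(OC)c(Oc2cc(OCC)c(OC)c(Oc3cc(OC)c(OC)c(OC)c3Oc3cc(OC)c(OCc4ccccc4)c(OC)c3)c2)c(OC)c1 | intermediate
30 | A–D tetramer phenol: as 29 with D4 OH | COc1cc(OC)c(Oc2cc(OCC)c(OC)c(Oc3cc(OC)c(OC)c(OC)c3Oc3cc(OC)c(O)c(OC)c3)c2)c(OC)c1 | intermediate
31 | A–F hexamer benzyl ether: as 30 with D4–O–E1; ring E 2-O–F1, 3,4,5-tri-OMe; ring F 3,5-di-OMe, 4-OBn | COc1cc(OC)c(Oc2cc(OCC)c(OC)c(Oc3cc(OC)c(OC)c(OC)c3Oc3cc(OC)c(Oc4cc(OC)c(OC)c(OC)c4Oc4cc(OC)c(OCc5ccccc5)c(OC)c4)c(OC)c3)c2)c(OC)c1 | intermediate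
32 | A–F hexamer phenol: as 31 with F4 OH | COc1cc(OC)c(Oc2cc(OCC)c(OC)c(Oc3cc(OC)c(OC)c(OC)c3Oc3cc(OC)c(Oc4cc(OC)c(OC)c(OC)c4Oc4cc(OC)c(O)c(OC)c4)c(OC)c3)c2)c(OC)c1 | intermediate
33 | fully alkylated octamer: as 32 with F4–O–G1; ring G 2-O–H1, 3,4,5-tri-OMe; ring H 3,4,5-tri-OMe | COc1cc(OC)c(Oc2cc(OCC)c(OC)c(Oc3cc(OC)c(OC)c(OC)c3Oc3cc(OC)c(Oc4cc(OC)c(OC)c(OC)c4Oc4cc(OC)c(Oc5cc(OC)c(OC)c(OC)c5Oc5cc(OC)c(OC)c(OC)c5)c(OC)c4)c(OC)c3)c2)c(OC)c1 | intermediate
34 | CNP0175816.0 (octameric polyphenol with 21 free hydroxyls, achiral) | Oc1cc(O)c(Oc2cc(O)c(O)c(Oc3cc(O)c(O)c(O)c3Oc3cc(O)c(Oc4cc(O)c(O)c(O)c4Oc4cc(O)c(Oc5cc(O)c(O)c(O)c5Oc5cc(O)c(O)c(O)c5)c(O)c4)c(O)c3)c2)c(O)c1 | target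

Total step count: 16. Longest linear sequence: 9 steps (1, 2, 4, 11, 12, 13, 14, 15, 16). The branches through steps 5, 6, 9 and through steps 7, 8, 9 are equally long.

Steps most likely to fail

Step 4. The terminal aryl ynol ether may oligomerise or be hydrated before the vinylogous-ester cyclobutenone opens, and the product phenol may intercept the vinylketene. The fallback sets out from 4 and returns at 16. Treating 4 with n-BuLi as in step 2 and quenching acetylide 6 with Me3SiCl in place of water should give trimethyl[(2,4,6-trimethoxyphenoxy)ethynyl]silane F1, a capped ynol ether that can be purified and stored. Heating F1 with 11 in toluene runs the same benzannulation. Silicon on the attacking carbon stabilises the positive charge that builds up on the neighbouring oxygen-bearing carbon, so the orientation is reinforced. The product should be 3-ethoxy-2-methoxy-5-(2,4,6-trimethoxyphenoxy)-6-(trimethylsilyl)phenol F2. Ipso-protodesilylation of this electron-rich arylsilane with CF3CO2H in CH2Cl2 then gives 16.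

Step 13. C–O bond formation at copper may be slow, because the phenoxide is flanked by two methoxy groups and the iodide by an aryloxy group. Hydrodeiodination and oxidative loss of the phenoxide could then take over. The fallback sets out from 26 and returns at 31, and it replaces copper catalysis by a trivalent iodine electrophile. Oxidation of 26 with mCPBA and TsOH·H2O in MeCN, followed by capture with 1,3,5-trimethoxybenzene, should give {2-[4-(benzyloxy)-3,5-dimethoxyphenoxy]-3,4,5-trimethoxyphenyl}(2,4,6-trimethoxyphenyl)iodonium tosylate F3. The potassium phenoxide of 30 (t-BuOK, THF–toluene, rt → 50 °C) then undergoes metal-free ligand coupling at iodine. This reaction type tolerates doubly ortho-substituted phenols and transfers the less electron-rich, ortho-substituted aryl group, giving 31.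

Step 16. Dealkylation may stop short as partly cleaved borates precipitate, and the pyrogallol-type rings may be oxidised by air during work-up and purification. The fallback sets out from 33 and returns at 34, and it turns the end game into a trap-and-release sequence. After the BBr3 treatment the crude polyphenol is not purified but acetylated at once (Ac2O, pyridine, argon) to the octamer henicosaacetate F4. This compound is stable to air and can be freed from partly alkylated material on silica gel. Acid methanolysis (AcCl in degassed MeOH, rt → 40 °C) and evaporation then release 34 without any basic or chromatographic exposure.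

Further compounds
F1 | step 4 | trimethyl[(2,4,6-trimethoxyphenoxy)ethynyl]silane | COc1cc(OC)c(OC#C[Si](C)(C)C)c(OC)c1
F2 | step 4 | 3-ethoxy-2-methoxy-5-(2,4,6-trimethoxyphenoxy)-6-(trimethylsilyl)phenol | CCOc1cc(Oc2c(OC)cc(OC)cc2OC)c([Si](C)(C)C)c(O)c1OC
F3 | step 13 | {2-[4-(benzyloxy)-3,5-dimethoxyphenoxy]-3,4,5-trimethoxyphenyl}(2,4,6-trimethoxyphenyl)iodonium tosylate | COc1cc(OC)c([I+]c2cc(OC)c(OC)c(OC)c2Oc2cc(OC)c(OCc3ccccc3)c(OC)c2)c(OC)c1.Cc1ccc(S(=O)(=O)[O-])cc1
F4 | step 16 | octamer henicosaacetate (34 with all 21 hydroxyls acetylated) | CC(=O)Oc1cc(OC(C)=O)c(Oc2cc(OC(C)=O)c(OC(C)=O)c(Oc3cc(OC(C)=O)c(OC(C)=O)c(OC(C)=O)c3Oc3cc(OC(C)=O)c(Oc4cc(OC(C)=O)c(OC(C)=O)c(OC(C)=O)c4Oc4cc(OC(C)=O)c(Oc5cc(OC(C)=O)c(OC(C)=O)c(OC(C)=O)c5Oc5cc(OC(C)=O)c(OC(C)=O)c(OC(C)=O)c5)c(OC(C)=O)c4)c(OC(C)=O)c3)c2)c(OC(C)=O)c1
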